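## Analysis of the target

The target is an unsymmetrical lignan dimer. One half is an olivil-type tetrahydrofuran: O1, C2 bearing ring A, C3 bearing CH2OH, C4 bearing OH and the CH2 of the isovanillyl ring B, C5H2. The other half is a cycloolivil-type tetralin: C1 bearing ring C, C2 bearing CH2OH, C3 bearing OH and CH2OH, C4H2, fused to ring D. The halves are joined by a biaryl bond between the carbons ortho to the phenolic OH of rings A and C. There are six stereocenters. In the tetrahydrofuran (2S,3R,4S), ring A is trans to the C3 CH2OH, which is cis to the benzyl group and trans to the tertiary OH. In the tetralin (1S,2S,3S), ring C is trans to the C2 CH2OH, which is cis to the C3 OH. The CH(CH2OH)–C(OH) pairs of the two halves have the same sense, so one chiral controller can serve both. The sensitive groups are four free phenols, two tertiary alcohols and the benzylic C2–O bond of the tetrahydrofuran, which lies para to a phenol oxygen, ionises in acid (ring B then closes to a second tetralin) and can be hydrogenolysed. The synthesis is hard because a hindered 2,2'-dioxygenated biaryl must be made between two elaborate, acid-labile halves that differ only subtly, each holding a quaternary carbinol center. The strategy rests on ring C, which carries in sequence the bond to ring A, H, tetralin C1, H, OMe and OH. Its four carbons CH–C(C1)–CH–C(OMe) are C6, C5, C4 and C3 of a 5-substituted 3-methoxy-2-pyrone, and the other two, C(ring A) and C(OH), are the carbons of an aryl ynol ether on ring A.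

## Retrosynthetic reasoning

**Protecting groups (45 ← 44 ← 43 ← 42).** No skeletal bond is cut. 42 carries five benzyl ethers (three phenols, two CH2OH), a silyl ether on the ring C phenol (it is formed silylated), a silyl ether on the tetrahydrofuran tertiary OH and an isopropylidene acetal on the tetralin diol. They are removed in the order fluoride-labile, acid-labile, hydrogenolysable, so that the acid step meets ring A while its para oxygen is still benzylated and the free polyphenol appears last.

**Ring C (42 ← 21 + 40).** Two ring C bonds are cut: C(ring A-bearing)–CH and C(O)–C(OMe). This leaves pyrone 40, with the tetralin at C5 and OMe at C3, and ynol ether 21 on ring A. The cut is made here because ring C is where the halves meet, so the ring construction also makes the biaryl bond and no aryl–aryl coupling of two hindered guaiacols is needed. Forward, the alkyne must add across pyrone C3 and C6 in one orientation, and the bridged lactone 41 must decarboxylate to the arene.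

**Ynol ether (21 ← 19 ← 17).** The ynol ether is the most fragile function of the route, so its oxygen is put on last: 21 comes from terminal alkyne 19 by oxygen transfer to the acetylide and O-silylation, and 19 from aryl iodide 17 by cross-coupling. An ester for homologation would not survive the hydride steps upstream; the iodide does, and it is already present in 4.

**Tetrahydrofuran from lactone (17 ← 16 ← 15 ← 14).** C5 is taken back to a lactone carbonyl. No bond is cut, but the ring of 14 becomes enolisable at C4, which is what allows the quaternary carbinol to be built under control of the ring.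

**Quaternary carbinol (14 ← 13 ← 10 + 12).** The C4–O and C4–CH2(ring B) bonds are cut in that order. Both groups enter an enolate anti to the C3 substituent; because the benzyl group goes in first and oxygen second, the OH ends up trans and the benzyl cis to CH2OBn, as the target requires. 12 comes from alcohol 11.

**Lactone core (10 ← 9 ← 8 ← 7 ← 3 + 5).** The C2–C3 bond and the lactone C–O bond are cut. This is a syn-aldol reaction of the succinate imide 3 (from 1 and 2) with aldehyde 5 (from 4), followed by lactonisation; the auxiliary sets C2 and C3 absolutely and the syn relationship becomes 2,3-trans on the ring.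

**Pyrone (40 ← 38 ← 37).** The pyrone O1–C2 and C3=C4 bonds are cut, then the C5–C6 bond. The acetaldehyde side chain of 37 supplies C5 and one CH; aminomethylenation gives the masked 2-substituted malondialdehyde 38, and an α-methoxy phosphonoacetate unit supplies C2 and C3 with the methoxy group in place.

**Side chain (37 ← 36 ← 35 ← 34 ← 33).** Only functional groups change: the aldehyde comes from a vinyl group by hydroboration and oxidation, the diol is masked as an acetal, and the diol comes from an α-hydroxy acid.

**Tetralin (33 ← 32).** The C1–C8a bond is cut. The precursor is the same kind of lactone as 14 with a vinyl group in place of the aryl group, so the lactone oxygen is an allylic leaving group and ring D closes onto the allyl cation. This reuses the stereochemical solution of the other half and sets C1 trans to C2 during ring closure.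

**Vinyl lactone (32 ← 31 ← 28 + 30; 28 ← 27 ← 25 ← 24 ← 3 + 22).** The disconnections are the same as for 14, with acrolein 22 as the aldehyde and bromide 30 (from 29) as the benzyl donor.

## Alternatives that were turned down

**Alternative 1:** The C1–C8a bond of the tetralin is cut in the complete dimer, leading back to the bis(tetrahydrofuran) A1, in which both halves are olivil-type rings and the ring B phenol is an acetate. Forward, acid would ionise the benzylic C–O bond of the tetrahydrofuran that carries the vanillyl group; the free-phenol ring would attack the cation and give the target monoacetate A2.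
- For: it is the shortest path, both halves come from one stereochemical series, the cyclisation is established for monomers of this class, and C1 would be set by a strongly trans-selective closure. On precedent for the key step it is stronger than the chosen route.
- Against: the two tetrahydrofurans of A1 ionise equally, since each benzylic carbon lies para to a phenol oxygen on near-identical rings. Discrimination rests only on the nucleophilicity of the pendant ring (phenol against aryl acetate). The unwanted cation can epimerise its carbon, be trapped by solvent or close slowly onto the acetylated ring.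
- A1 also still needs an unsymmetrical coupling of two hindered guaiacols.
- Comparison: the chosen route distinguishes the halves by construction and never exposes a doubly acid-labile dimer to strong acid, at the cost of more steps.

**Alternative 2:** Ring D is cut at three bonds (C4a–C8a and the two bonds flanking the silicon- and methoxy-bearing carbons), leading to the acyclic diyne A3 with a silicon-tethered methoxyalkyne. Forward, RhCl(PPh3)3, a monovalent rhodium complex, would cyclotrimerise the three alkynes to A4, closing arene, carbocycle and a temporary siloxane ring together.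
- For: the (2+2+2) reaction is well precedented and the tether fixes the regiochemistry. On precedent it is stronger than the chosen key step.
- Against: it spends the key step on ring D, a guaiacol that the benzyl alcohol 29 supplies ready-made. All three stereocenters must be set in an open chain, including C1, which is both benzylic and propargylic and therefore hard to set and easy to epimerise.
- An aryl C–Si to C–OH oxidation is added, and the biaryl bond already present in A3 must be made by some other method.
- Comparison: the chosen route builds the ring at which the halves meet, so its ring construction is also the fragment union.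

**Alternative 3:** The bond between C4 of the tetrahydrofuran and the ring B CH2 is cut, leading to ketone A5, whose C3 CH2O arm carries ring B as a benzylic ether. Forward, irradiation would excite the ketone, which abstracts a benzylic hydrogen from that ether; the 1,5-biradical would close to the cis-fused hydroxy furofuran A6 (Norrish–Yang cyclisation). Hydrogenolysis of the new benzylic C–O bond would then free the benzyl group and the CH2OH.
- For: the cis ring fusion dictates the configuration of the tertiary carbinol relative to C3 without any facial selection by a reagent. On this point it is stronger than the chosen route, which needs an enolate alkylation and an enolate oxidation.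
- Against: the abstraction must choose one benzylic CH2 among several benzyl ethers, α-cleavage of the α,α'-dioxygenated ketone competes, and the aryl chromophores absorb the light.
- The step comes late, on a substrate that already holds the tetralin and the biaryl, and one of two benzylic C–O bonds must then be hydrogenolysed selectively beside benzyl ethers. The union of the halves is not addressed.
- Comparison: the chosen route places its risk in the step that joins the halves and reaches both precursors by ground-state reactions.

Key step: step 29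

Assumption: 2, 11 and 29 are bought (each is one or two routine steps from a bulk chemical); locants in names follow the skeleton numbering of the analysis (tetrahydrofuran or lactone: O1, C2 aryl or vinyl, C3, C4, C5; tetralin: C1 to C4), also where systematic rules would number otherwise.

## Steps

Step 1
Reactants: 1 (S)-4-benzyl-1,3-oxazolidin-2-one; 2 methyl 4-chloro-4-oxobutanoate
Product: 3 methyl 4-[(4S)-4-benzyl-2-oxo-1,3-oxazolidin-3-yl]-4-oxobutanoate
Conditions: n-BuLi, THF, −78 °C; then 2, −78 → 0 °C
Reagents that add atoms: none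
Why: N-Acylation of the lithiated oxazolidinone by an acid chloride at low temperature is the standard entry to such imides and leaves the methyl ester untouched.

Step 2
Reactants: 4 5-iodovanillin
Product: 5 4-(benzyloxy)-3-iodo-5-methoxybenzaldehyde
Conditions: BnBr, K2CO3, DMF, rt
Reagents that add atoms: benzyl bromide, BrCc1ccccc1
Why: Williamson etherification of an acidic iodophenol; the benzyl ether lasts until the final hydrogenolysis.

Step 3
Reactants: 3 succinate imide; 5 4-(benzyloxy)-3-iodo-5-methoxybenzaldehyde
Product: 7 (4S)-4-benzyl-3-{[(2S,3S)-2-(4-benzyloxy-3-iodo-5-methoxyphenyl)-5-oxotetrahydrofuran-3-yl]carbonyl}-1,3-oxazolidin-2-one (2,3-trans lactone), via syn-aldol hydroxy ester 6 (not isolated)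
Conditions: Bu2BOTf, i-Pr2NEt, CH2Cl2, 0 → −78 °C; 5, −78 → 0 °C; pH 7 buffer, MeOH, H2O2; then PPTS (cat.), PhMe, 60 °C
Reagents that add atoms: none
Why: Evans syn-aldol reaction: the Z-boron enolate of the imide (not of the ester) reacts through a Zimmerman–Traxler chair on the face left open by the auxiliary benzyl group, which sets the carbinol carbon (S) and the α-carbon (S) together. The γ-hydroxy ester 6 then lactonises, and the syn relationship becomes trans on the ring.

Step 4
Reactants: 7 lactone imide
Product: 8 (2S,3S)-2-(4-benzyloxy-3-iodo-5-methoxyphenyl)-5-oxotetrahydrofuran-3-carboxylic acid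
Conditions: LiOH, H2O2, THF/H2O, 0 °C; Na2SO3; HCl to pH 2
Reagents that add atoms: hydrogen peroxide, OO
Why: Hydroperoxide attacks the exocyclic imide carbonyl selectively and releases the auxiliary; any lactone opened by hydroxide recloses on acidification, since only the benzylic hydroxyl can reach a carboxyl through a five-membered ring.

Step 5
Reactants: 8 lactone acid
Product: 9 (2S,3R)-2-(4-benzyloxy-3-iodo-5-methoxyphenyl)-3-(hydroxymethyl)tetrahydrofuran-5-one
Conditions: BH3·SMe2, THF, 0 °C → rt; MeOH
Reagents that add atoms: none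
Why: Borane reduces a carboxylic acid through its acyloxyborane much faster than a lactone, and the neutral medium avoids the acyl migration (translactonisation) that a free alkoxide would cause; aryl iodide and benzyl ether are inert.

Step 6
Reactants: 9 hydroxymethyl lactone
Product: 10 (2S,3R)-2-(4-benzyloxy-3-iodo-5-methoxyphenyl)-3-[(benzyloxy)methyl]tetrahydrofuran-5-one
Conditions: BnOC(=NH)CCl3, TfOH (cat.), CH2Cl2/cyclohexane, 0 °C → rt
Reagents that add atoms: benzyl 2,2,2-trichloroacetimidate, ClC(Cl)(Cl)C(=N)OCc1ccccc1
Why: Acid-catalysed benzylation with the trichloroacetimidate avoids the alkoxide that would translactonise this β-hydroxymethyl lactone.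

Step 7
Reactants: 11 3-(benzyloxy)-4-methoxybenzyl alcohol
Product: 12 3-(benzyloxy)-4-methoxybenzyl bromide
Conditions: PBr3, Et2O, 0 °C
Reagents that add atoms: phosphorus tribromide, BrP(Br)Br
Why: Standard bromination of an electron-rich benzylic alcohol; the bromide is used at once because it self-alkylates on storage.

Step 8
Reactants: 10 benzyl-protected lactone; 12 3-(benzyloxy)-4-methoxybenzyl bromide
Product: 13 (2S,3R,4S)-4-(3-benzyloxy-4-methoxybenzyl)-2-(4-benzyloxy-3-iodo-5-methoxyphenyl)-3-[(benzyloxy)methyl]tetrahydrofuran-5-one (all-trans)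
Conditions: LiN(SiMe3)2, THF, −78 °C; 12, DMPU, −78 → −40 °C
Reagents that add atoms: none
Why: Alkylation of the lactone lithium enolate; the electrophile enters anti to the adjacent C3 CH2OBn group, giving the 3,4-trans product, as is general for β-substituted γ-butyrolactones.

Step 9
Reactants: 13 benzylated lactone
Product: 14 (2S,3R,4S)-4-(3-benzyloxy-4-methoxybenzyl)-2-(4-benzyloxy-3-iodo-5-methoxyphenyl)-3-[(benzyloxy)methyl]-4-hydroxytetrahydrofuran-5-one (OH trans to CH2OBn)
Conditions: KN(SiMe3)2, THF, −78 °C; 2-(phenylsulfonyl)-3-phenyloxaziridine, −78 °C; aq. NH4Cl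
Reagents that add atoms: 2-(phenylsulfonyl)-3-phenyloxaziridine, O=S(=O)(N1OC1c1ccccc1)c1ccccc1
Why: Davis hydroxylation of the potassium enolate; the oxidant attacks the planar enolate anti to the C3 CH2OBn group, so the new hydroxyl is trans and the benzyl group cis to CH2OBn. This sets the C4 (S) carbinol of the tetrahydrofuran half.

Step 10
Reactants: 14 hydroxy lactone
Product: 15 lactol of 14 (C5 now CHOH; anomeric mixture)
Conditions: i-Bu2AlH (2.5 equiv), CH2Cl2, −78 °C; aq. KNaC4H4O6
Reagents that add atoms: none
Why: Partial reduction of a lactone at −78 °C, where the aluminium hemiacetal is stable; one equivalent of hydride is used up by the free tertiary hydroxyl.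

Step 11
Reactants: 15 lactol
Product: 16 (2S,3R,4S)-4-(3-benzyloxy-4-methoxybenzyl)-2-(4-benzyloxy-3-iodo-5-methoxyphenyl)-3-[(benzyloxy)methyl]tetrahydrofuran-4-ol
Conditions: Et3SiH, BF3·OEt2, CH2Cl2, −78 → −40 °C; aq. NaHCO3
Reagents that add atoms: none
Why: Ionic hydrogenation: BF3 ionises the lactol to the cyclic oxocarbenium ion and the silane delivers hydride, turning C5 into CH2 without touching C2 to C4. At low temperature the benzylic C2–O bond, deactivated by the meta iodine, should not ionise.

Step 12
Reactants: 16 tetrahydrofuranol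
Product: 17 triethylsilyl ether of 16 at the tertiary hydroxyl
Conditions: Et3SiOTf, 2,6-lutidine, CH2Cl2, 0 °C
Reagents that add atoms: triethylsilyl triflate, CC[Si](CC)(CC)OS(=O)(=O)C(F)(F)F
Why: A silyl triflate with a hindered base silylates even a tertiary alcohol; the ether blocks the hydroxyl during the acetylide and ynolate steps and the cycloaddition, and is cleaved by fluoride at the end.

Step 13
Reactants: 17 aryl iodide
Product: 19 terminal aryl alkyne (ethynyl in place of iodine on ring A), via trimethylsilyl alkyne 18 (not isolated)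
Conditions: HC≡CSiMe3, Pd(PPh3)2Cl2 (3 mol %), copper iodide CuI (5 mol %), Et3N, THF, 40 °C; then K2CO3, MeOH, rt
Reagents that add atoms: ethynyltrimethylsilane, C#C[Si](C)(C)C
Why: Sonogashira coupling of the aryl iodide, followed in the same flask by methanolysis of the C–Si bond; the mild temperature does not stress the silyl ether or the benzylic ether.

Step 14
Reactants: 19 terminal alkyne
Product: 21 fragment 1: triisopropylsilyl ynol ether on ring A of the protected tetrahydrofuran half, via lithium ynolate 20 (not isolated)
Conditions: LiN(SiMe3)2 (2.1 equiv), t-BuOOH (anhydrous, 1.05 equiv), THF, −78 → 0 °C; then i-Pr3SiOTf, −78 °C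
Reagents that add atoms: tert-butyl hydroperoxide, CC(C)(C)OO; triisopropylsilyl triflate, CC(C)[Si](OS(=O)(=O)C(F)(F)F)(C(C)C)C(C)C
Why: The lithium acetylide attacks the electrophilic oxygen of lithium tert-butyl peroxide to give ynolate 20, which the bulky silyl triflate traps on oxygen. The oxygen is introduced only now because an ynol ether would not survive the earlier steps.

Step 15
Reactants: 3 succinate imide; 22 acrolein
Product: 24 (4S)-4-benzyl-3-{[(2R,3S)-5-oxo-2-vinyltetrahydrofuran-3-yl]carbonyl}-1,3-oxazolidin-2-one (2,3-trans lactone), via syn-aldol hydroxy ester 23 (not isolated)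
Conditions: Bu2BOTf, i-Pr2NEt, CH2Cl2, 0 → −78 °C; 22, −78 → 0 °C; pH 7 buffer, MeOH, H2O2; then PPTS (cat.), PhMe, 50 °C
Reagents that add atoms: none
Why: The same Evans syn-aldol and lactonisation as in step 3; boron enolates add 1,2 to enals. The auxiliary fixes the α-carbon (S), which becomes tetralin C2; the allylic carbinol center is ionised later.

Step 16
Reactants: 24 vinyl lactone imide
Product: 25 (2R,3S)-5-oxo-2-vinyltetrahydrofuran-3-carboxylic acid
Conditions: LiOH, H2O2, THF/H2O, 0 °C; Na2SO3; HCl to pH 2
Reagents that add atoms: hydrogen peroxide, OO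
Why: Selective hydroperoxide cleavage of the imide as in step 4; basic peroxide does not epoxidise the unactivated vinyl group.

Step 17
Reactants: 25 vinyl lactone acid
Product: 27 (2R,3R)-3-(hydroxymethyl)-2-vinyltetrahydrofuran-5-one, via mixed carbonic anhydride 26 (not isolated)
Conditions: i-BuOCOCl, N-methylmorpholine, THF, −15 °C; then NaBH4, H2O, −15 → 0 °C; AcOH quench
Reagents that add atoms: none
Why: Borane is excluded because it would hydroborate the vinyl group. The mixed anhydride 26 is reduced by borohydride within minutes in the cold, where the lactone and alkene survive and acyl migration stays slow.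

Step 18
Reactants: 27 hydroxymethyl vinyl lactone
Product: 28 (2R,3R)-3-[(benzyloxy)methyl]-2-vinyltetrahydrofuran-5-one
Conditions: BnOC(=NH)CCl3, TfOH (cat.), CH2Cl2/cyclohexane, 0 °C → rt
Reagents that add atoms: benzyl 2,2,2-trichloroacetimidate, ClC(Cl)(Cl)C(=N)OCc1ccccc1
Why: Acid-catalysed benzylation, chosen for the same reason as in step 6.

Step 19
Reactants: 29 4-(benzyloxy)-3-methoxybenzyl alcohol
Product: 30 4-(benzyloxy)-3-methoxybenzyl bromide
Conditions: PBr3, Et2O, 0 °C
Reagents that add atoms: phosphorus tribromide, BrP(Br)Br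
Why: Bromination of the benzylic alcohol as in step 7.

Step 20
Reactants: 28 benzyl-protected vinyl lactone; 30 4-(benzyloxy)-3-methoxybenzyl bromide
Product: 31 (2R,3R,4S)-4-(4-benzyloxy-3-methoxybenzyl)-3-[(benzyloxy)methyl]-2-vinyltetrahydrofuran-5-one (all-trans)
Conditions: LiN(SiMe3)2, THF, −78 °C; 30, DMPU, −78 → −40 °C
Reagents that add atoms: none
Why: Enolate alkylation anti to the C3 CH2OBn group, as in step 8.

Step 21
Reactants: 31 benzylated vinyl lactone
Product: 32 (2R,3R,4S)-4-(4-benzyloxy-3-methoxybenzyl)-3-[(benzyloxy)methyl]-4-hydroxy-2-vinyltetrahydrofuran-5-one (OH trans to CH2OBn)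
Conditions: KN(SiMe3)2, THF, −78 °C; 2-(phenylsulfonyl)-3-phenyloxaziridine, −78 °C; aq. NH4Cl
Reagents that add atoms: 2-(phenylsulfonyl)-3-phenyloxaziridine, O=S(=O)(N1OC1c1ccccc1)c1ccccc1
Why: Davis hydroxylation anti to the C3 CH2OBn group, as in step 9; it sets the carbinol that becomes tetralin C3 (S), with OH cis to the future C2 CH2OBn on the tetralin.

Step 22
Reactants: 32 hydroxy vinyl lactone
Product: 33 (1R,2S,3S)-7-(benzyloxy)-2-[(benzyloxy)methyl]-3-hydroxy-6-methoxy-1-vinyl-1,2,3,4-tetrahydronaphthalene-3-carboxylic acid (vinyl trans to CH2OBn)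
Conditions: BF3·OEt2 (2 equiv), CH2Cl2, −20 → 0 °C; aq. NaHCO3, then acidify
Reagents that add atoms: none
Why: Intramolecular Friedel–Crafts allylic alkylation: BF3 ionises the allylic lactone C–O bond and the guaiacyl ring attacks the inner carbon of the allyl cation, para to its methoxy group, closing the six-membered ring. A chair-like transition state with vinyl and CH2OBn both pseudo-equatorial should give the 1,2-trans tetralin (C1 set here); C2 and C3 are carried over unchanged from 32.

Step 23
Reactants: 33 tetralin hydroxy acid
Product: 34 (1R,2S,3S)-7-(benzyloxy)-2-[(benzyloxy)methyl]-3-(hydroxymethyl)-6-methoxy-1-vinyl-1,2,3,4-tetrahydronaphthalen-3-ol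
Conditions: LiAlH4, THF, 0 °C → reflux; H2O, aq. NaOH work-up
Reagents that add atoms: none
Why: LiAlH4 reduces the α-hydroxy acid to the 1,2-diol; borane is again avoided because of the vinyl group.

Step 24
Reactants: 34 tetralin diol
Product: 35 isopropylidene acetal of 34 (spiro-dioxolane joining the C3 oxygen to the C3 CH2O)
Conditions: Me2C(OMe)2, PPTS (cat.), CH2Cl2, rt
Reagents that add atoms: 2,2-dimethoxypropane, COC(C)(C)OC
Why: Acetalisation of the tertiary/primary 1,2-diol as a five-membered acetal; it masks both hydroxyls through the oxidation, the olefination and the cycloaddition.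

Step 25
Reactants: 35 vinyl tetralin acetal
Product: 36 primary alcohol (2-hydroxyethyl in place of vinyl at C1)
Conditions: 9-BBN, THF, 0 °C → rt; then NaOH, H2O2, 0 °C
Reagents that add atoms: hydrogen peroxide, OO
Why: Anti-Markovnikov hydroboration of the monosubstituted alkene and oxidation of the C–B bond; no other alkene or reducible group is present.

Step 26
Reactants: 36 primary alcohol
Product: 37 tetralin-1-acetaldehyde (CH2CHO at C1)
Conditions: Dess–Martin periodinane, NaHCO3, CH2Cl2, 0 °C → rt
Reagents that add atoms: none
Why: Dess–Martin oxidation under buffered conditions; the nearest stereocenter (C1) is β to the aldehyde and cannot enolise.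

Step 27
Reactants: 37 tetralin-1-acetaldehyde
Product: 38 (E)-3-(dimethylamino)-2-(tetralin-1-yl)acrylaldehyde (vinylogous formamide; configurationally labile)
Conditions: t-BuOCH(NMe2)2, PhMe, 70 °C
Reagents that add atoms: tert-butoxybis(dimethylamino)methane, CN(C)C(OC(C)(C)C)N(C)C
Why: Aminomethylenation of the aldehyde α-CH2 with Bredereck's reagent gives a masked 2-substituted malondialdehyde, which supplies pyrone C4, C5 and C6; tetralin C1 is not acidic and keeps its configuration.

Step 28
Reactants: 38 vinylogous formamide
Product: 40 fragment 2: 3-methoxy-5-(tetralin-1-yl)-2H-pyran-2-one with the protected (1R,2S,3S)-tetralin of 35, via aminodienoate 39 (not isolated)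
Conditions: (MeO)2P(O)CH(OMe)CO2Me, NaH, THF, 0 → 60 °C; then AcOH, H2O (5 equiv), acetone, 50 °C
Reagents that add atoms: methyl 2-(dimethoxyphosphoryl)-2-methoxyacetate, COC(=O)C(OC)P(=O)(OC)OC
Why: Horner–Wadsworth–Emmons olefination of the formyl group gives the push–pull aminodienoate 39, whose double bonds equilibrate freely. Mild aqueous acid then hydrolyses the enamine and the dienol lactonises onto the ester to the 2-pyrone, while acetone as solvent protects the acetal by mass action. A methoxymalonate could not serve here, because it has only one acidic hydrogen and cannot form the C3=C4 bond by condensation.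

Step 29
Reactants: 21 fragment 1 (ynol ether); 40 fragment 2 (pyrone)
Product: 42 fully protected biaryl (triisopropylsilyl ether on the new ring C), via cycloadduct 41 (not isolated)
Conditions: 21 (1.5 equiv), PhMe (1 M), 110 °C, sealed tube, argon
Reagents that add atoms: none
Why: Proposed new method: a 3-alkoxy-2-pyrone has not been shown to undergo the pyrone–alkyne (4+2) cycloaddition and decarboxylation with a silyl ynol ether; the closest known reaction type is that benzannulation for electron-poor 2-pyrones with ynamines or ketene acetals (inverse electron demand). The pyrone C3=C4–C5=C6 unit is the 4π component and the C≡C bond of 21 the 2π component: the alkyne carbon bearing ring A, which is β to the siloxy group and therefore the nucleophilic terminus, should bond to pyrone C6, the δ-position of the unsaturated lactone and its most electrophilic diene terminus, while the siloxy-bearing carbon bonds to C3; a concerted asynchronous transition state and a stepwise path through a ketenium–dienolate zwitterion lead to the same bridged lactone 41. Ring C is thereby closed by a (4+2) annulation, two carbons being added across the ends of a four-carbon diene with both new bonds formed in one operation, and retro-(4+2) loss of CO2 from 41, driven by aromatisation, should follow at or below the reaction temperature. The step creates no lasting stereocenter, since both bridgeheads of 41 become arene carbons, so the face of approach is immaterial; the six existing centers are remote from the reacting atoms and are not epimerisable under neutral heating. The selectivity needed is regiochemical and is secured by this polarity match, because the reverse orientation would force the nucleophilic alkyne carbon onto C3, which is α to the carbonyl, oxygen-substituted and not electrophilic. The open question is rate, because the methoxy group at C3 raises the diene LUMO: the ynol ether is therefore used in excess at high concentration, and the temperature is held at the limit that a triisopropylsilyl ynol ether tolerates before it rearranges to the silylketene.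

Step 30
Reactants: 42 protected biaryl
Product: 43 ring C phenol and tetrahydrofuran tertiary alcohol set free (five benzyl ethers and the acetal kept)
Conditions: Bu4NF, THF, 0 °C → rt; aq. NH4Cl
Reagents that add atoms: none
Why: Fluoride cleaves the aryl triisopropylsilyl ether and the tertiary triethylsilyl ether in one operation; benzyl ethers and the acetal are unaffected.

Step 31
Reactants: 43 desilylated biaryl
Product: 44 pentabenzyl ether of the target (tetralin C3 OH and CH2OH set free)
Conditions: AcOH/THF/H2O (3:1:1), 40 °C
Reagents that add atoms: none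
Why: Mild aqueous acid hydrolyses the isopropylidene acetal. It is done while ring A still carries its benzyl ether and at modest temperature, so that the benzylic C2–O bond of the tetrahydrofuran does not ionise and close onto ring B.

Step 32
Reactants: 44 pentabenzyl ether
Product: 45 target CNP0252244.1
Conditions: H2 (1 atm), Pd on carbon (10 %), EtOAc/MeOH, rt
Reagents that add atoms: none
Why: Hydrogenolysis of the five benzyl ethers under neutral conditions, where O-benzyl groups cleave much faster than the cyclic 2-aryl ether; no stereocenter is touched.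

## Compound list

1 | (S)-4-benzyl-1,3-oxazolidin-2-one | O=C1N[C@@H](Cc2ccccc2)CO1 | starting material
2 | methyl 4-chloro-4-oxobutanoate | COC(=O)CCC(Cl)=O | starting material
3 | methyl 4-[(4S)-4-benzyl-2-oxo-1,3-oxazolidin-3-yl]-4-oxobutanoate | COC(=O)CCC(=O)N1[C@@H](Cc2ccccc2)COC1=O | intermediate
4 | 5-iodovanillin | COc1cc(C=O)cc(I)c1O | starting material
5 | 4-(benzyloxy)-3-iodo-5-methoxybenzaldehyde | COc1cc(C=O)cc(I)c1OCc1ccccc1 | intermediate
6 | syn-aldol hydroxy ester, methyl (3S,4S)-3-(auxiliary-carbonyl)-4-aryl-4-hydroxybutanoate | COC(=O)C[C@H](C(=O)N1[C@@H](Cc2ccccc2)COC1=O)[C@H](O)c1cc(OC)c(OCc2ccccc2)c(I)c1 | intermediate (not isolated)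
7 | (2S,3S)-2-aryl-5-oxotetrahydrofuran-3-carbonyl imide of the (S)-auxiliary (2,3-trans) | O=C1C[C@H](C(=O)N2[C@@H](Cc3ccccc3)COC2=O)[C@@H](c2cc(OC)c(OCc3ccccc3)c(I)c2)O1 | intermediate
8 | (2S,3S)-2-(4-benzyloxy-3-iodo-5-methoxyphenyl)-5-oxotetrahydrofuran-3-carboxylic acid | O=C1C[C@H](C(=O)O)[C@@H](c2cc(OC)c(OCc3ccccc3)c(I)c2)O1 | intermediate
9 | (2S,3R)-2-(4-benzyloxy-3-iodo-5-methoxyphenyl)-3-(hydroxymethyl)tetrahydrofuran-5-one | O=C1C[C@H](CO)[C@@H](c2cc(OC)c(OCc3ccccc3)c(I)c2)O1 | intermediate
10 | (2S,3R)-2-(4-benzyloxy-3-iodo-5-methoxyphenyl)-3-[(benzyloxy)methyl]tetrahydrofuran-5-one | O=C1C[C@H](COCc2ccccc2)[C@@H](c2cc(OC)c(OCc3ccccc3)c(I)c2)O1 | intermediate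
11 | 3-(benzyloxy)-4-methoxybenzyl alcohol | COc1ccc(CO)cc1OCc1ccccc1 | starting material
12 | 3-(benzyloxy)-4-methoxybenzyl bromide | COc1ccc(CBr)cc1OCc1ccccc1 | intermediate
13 | (2S,3R,4S)-4-(3-benzyloxy-4-methoxybenzyl)-2-(4-benzyloxy-3-iodo-5-methoxyphenyl)-3-[(benzyloxy)methyl]tetrahydrofuran-5-one | COc1ccc(C[C@@H]2C(=O)O[C@H](c3cc(OC)c(OCc4ccccc4)c(I)c3)[C@H]2COCc2ccccc2)cc1OCc1ccccc1 | intermediate
14 | (2S,3R,4S)-4-hydroxy derivative of 13 (OH trans to CH2OBn) | COc1ccc(C[C@@]2(O)C(=O)O[C@H](c3cc(OC)c(OCc4ccccc4)c(I)c3)[C@H]2COCc2ccccc2)cc1OCc1ccccc1 | intermediate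
15 | lactol of 14 (C5 hemiacetal, anomeric mixture) | COc1ccc(C[C@@]2(O)C(O)O[C@H](c3cc(OC)c(OCc4ccccc4)c(I)c3)[C@H]2COCc2ccccc2)cc1OCc1ccccc1 | intermediate
16 | (2S,3R,4S)-4-(3-benzyloxy-4-methoxybenzyl)-2-(4-benzyloxy-3-iodo-5-methoxyphenyl)-3-[(benzyloxy)methyl]tetrahydrofuran-4-ol | COc1ccc(C[C@@]2(O)CO[C@H](c3cc(OC)c(OCc4ccccc4)c(I)c3)[C@H]2COCc2ccccc2)cc1OCc1ccccc1 | intermediate
17 | triethylsilyl ether of 16 | COc1ccc(C[C@@]2(O[Si](CC)(CC)CC)CO[C@H](c3cc(OC)c(OCc4ccccc4)c(I)c3)[C@H]2COCc2ccccc2)cc1OCc1ccccc1 | intermediate
18 | trimethylsilylethynyl analogue of 17 (alkyne in place of iodine) | COc1ccc(C[C@@]2(O[Si](CC)(CC)CC)CO[C@H](c3cc(OC)c(OCc4ccccc4)c(C#C[Si](C)(C)C)c3)[C@H]2COCc2ccccc2)cc1OCc1ccccc1 | intermediate (not isolated)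
19 | ethynyl analogue of 17 (terminal alkyne on ring A) | COc1ccc(C[C@@]2(O[Si](CC)(CC)CC)CO[C@H](c3cc(OC)c(OCc4ccccc4)c(C#C)c3)[C@H]2COCc2ccccc2)cc1OCc1ccccc1 | intermediate
20 | lithium ynolate of 19 | COc1ccc(C[C@@]2(O[Si](CC)(CC)CC)CO[C@H](c3cc(OC)c(OCc4ccccc4)c(C#C[O-])c3)[C@H]2COCc2ccccc2)cc1OCc1ccccc1.[Li+] | intermediate (not isolated)
21 | fragment 1, ring A triisopropylsilyl ynol ether of the protected (2S,3R,4S)-tetrahydrofuran half | COc1ccc(C[C@@]2(O[Si](CC)(CC)CC)CO[C@H](c3cc(OC)c(OCc4ccccc4)c(C#CO[Si](C(C)C)(C(C)C)C(C)C)c3)[C@H]2COCc2ccccc2)cc1OCc1ccccc1 | intermediate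
22 | acrolein | C=CC=O | starting material
23 | syn-aldol hydroxy ester from 3 and acrolein | COC(=O)C[C@H](C(=O)N1[C@@H](Cc2ccccc2)COC1=O)[C@H](O)C=C | intermediate (not isolated)
24 | (2R,3S)-5-oxo-2-vinyltetrahydrofuran-3-carbonyl imide of the (S)-auxiliary (2,3-trans) | O=C1C[C@H](C(=O)N2[C@@H](Cc3ccccc3)COC2=O)[C@@H](C=C)O1 | intermediate
25 | (2R,3S)-5-oxo-2-vinyltetrahydrofuran-3-carboxylic acid | O=C1C[C@H](C(=O)O)[C@@H](C=C)O1 | intermediate
26 | isobutyl carbonic mixed anhydride of 25 | O=C1C[C@H](C(=O)OC(=O)OCC(C)C)[C@@H](C=C)O1 | intermediate (not isolated)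
27 | (2R,3R)-3-(hydroxymethyl)-2-vinyltetrahydrofuran-5-one | O=C1C[C@H](CO)[C@@H](C=C)O1 | intermediate
28 | (2R,3R)-3-[(benzyloxy)methyl]-2-vinyltetrahydrofuran-5-one | O=C1C[C@H](COCc2ccccc2)[C@@H](C=C)O1 | intermediate
29 | 4-(benzyloxy)-3-methoxybenzyl alcohol | COc1cc(CO)ccc1OCc1ccccc1 | starting material
30 | 4-(benzyloxy)-3-methoxybenzyl bromide | COc1cc(CBr)ccc1OCc1ccccc1 | intermediate
31 | (2R,3R,4S)-4-(4-benzyloxy-3-methoxybenzyl)-3-[(benzyloxy)methyl]-2-vinyltetrahydrofuran-5-one | COc1cc(C[C@@H]2C(=O)O[C@H](C=C)[C@H]2COCc2ccccc2)ccc1OCc1ccccc1 | intermediate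
32 | (2R,3R,4S)-4-hydroxy derivative of 31 (OH trans to CH2OBn) | COc1cc(C[C@@]2(O)C(=O)O[C@H](C=C)[C@H]2COCc2ccccc2)ccc1OCc1ccccc1 | intermediate
33 | (1R,2S,3S)-7-(benzyloxy)-2-[(benzyloxy)methyl]-3-hydroxy-6-methoxy-1-vinyl-1,2,3,4-tetrahydronaphthalene-3-carboxylic acid | C=C[C@H]1c2cc(OCc3ccccc3)c(OC)cc2C[C@@](O)(C(=O)O)[C@@H]1COCc1ccccc1 | intermediate
34 | (1R,2S,3S)-7-(benzyloxy)-2-[(benzyloxy)methyl]-3-(hydroxymethyl)-6-methoxy-1-vinyl-1,2,3,4-tetrahydronaphthalen-3-ol | C=C[C@H]1c2cc(OCc3ccccc3)c(OC)cc2C[C@@](O)(CO)[C@@H]1COCc1ccccc1 | intermediate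
35 | isopropylidene acetal of 34 (spiro-dioxolane at C3) | C=C[C@H]1c2cc(OCc3ccccc3)c(OC)cc2C[C@]2(OC(C)(C)OC2)[C@@H]1COCc1ccccc1 | intermediate
36 | 2-hydroxyethyl analogue of 35 (CH2CH2OH at C1) | OCC[C@H]1c2cc(OCc3ccccc3)c(OC)cc2C[C@]2(OC(C)(C)OC2)[C@@H]1COCc1ccccc1 | intermediate
37 | tetralin-1-acetaldehyde (CH2CHO at C1 of the protected tetralin) | O=CC[C@H]1c2cc(OCc3ccccc3)c(OC)cc2C[C@]2(OC(C)(C)OC2)[C@@H]1COCc1ccccc1 | intermediate
38 | (E)-3-(dimethylamino)-2-(protected tetralin-1-yl)acrylaldehyde | CN(C)/C=C(/C=O)[C@H]1c2cc(OCc3ccccc3)c(OC)cc2C[C@]2(OC(C)(C)OC2)[C@@H]1COCc1ccccc1 | intermediate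
39 | methyl 5-(dimethylamino)-2-methoxy-4-(protected tetralin-1-yl)penta-2,4-dienoate (labile alkene geometry, mixture) | COC(=O)C(OC)=CC(=CN(C)C)[C@H]1c2cc(OCc3ccccc3)c(OC)cc2C[C@]2(OC(C)(C)OC2)[C@@H]1COCc1ccccc1 | intermediate (not isolated)
40 | fragment 2, 3-methoxy-5-[(1R,2S,3S)-protected tetralin-1-yl]-2H-pyran-2-one | COc1cc([C@H]2c3cc(OCc4ccccc4)c(OC)cc3C[C@]3(OC(C)(C)OC3)[C@@H]2COCc2ccccc2)coc1=O | intermediate
41 | bridged lactone cycloadduct (2-oxabicyclo[2.2.2]octa-5,7-dien-3-one core, bridgehead configuration not defined) | COc1ccc(C[C@@]2(O[Si](CC)(CC)CC)CO[C@H](c3cc(OC)c(OCc4ccccc4)c(C4=C(O[Si](C(C)C)(C(C)C)C(C)C)C5(OC)C=C([C@H]6c7cc(OCc8ccccc8)c(OC)cc7C[C@]7(OC(C)(C)OC7)[C@@H]6COCc6ccccc6)C4OC5=O)c3)[C@H]2COCc2ccccc2)cc1OCc1ccccc1 | intermediate (not isolated)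
42 | fully protected biaryl: five benzyl ethers, ring C triisopropylsilyl ether, tertiary triethylsilyl ether, isopropylidene acetal | COc1ccc(C[C@@]2(O[Si](CC)(CC)CC)CO[C@H](c3cc(OC)c(OCc4ccccc4)c(-c4cc([C@H]5c6cc(OCc7ccccc7)c(OC)cc6C[C@]6(OC(C)(C)OC6)[C@@H]5COCc5ccccc5)cc(OC)c4O[Si](C(C)C)(C(C)C)C(C)C)c3)[C@H]2COCc2ccccc2)cc1OCc1ccccc1 | intermediate
43 | desilylated biaryl (ring C phenol and tetrahydrofuran tertiary OH free) | COc1ccc(C[C@@]2(O)CO[C@H](c3cc(OC)c(OCc4ccccc4)c(-c4cc([C@H]5c6cc(OCc7ccccc7)c(OC)cc6C[C@]6(OC(C)(C)OC6)[C@@H]5COCc5ccccc5)cc(OC)c4O)c3)[C@H]2COCc2ccccc2)cc1OCc1ccccc1 | intermediate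
44 | pentabenzyl ether of the target | COc1ccc(C[C@@]2(O)CO[C@H](c3cc(OC)c(OCc4ccccc4)c(-c4cc([C@H]5c6cc(OCc7ccccc7)c(OC)cc6C[C@@](O)(CO)[C@@H]5COCc5ccccc5)cc(OC)c4O)c3)[C@H]2COCc2ccccc2)cc1OCc1ccccc1 | intermediate
45 | CNP0252244.1 | COc1ccc(C[C@@]2(O)CO[C@H](c3cc(OC)c(O)c(-c4cc([C@H]5c6cc(O)c(OC)cc6C[C@@](O)(CO)[C@@H]5CO)cc(OC)c4O)c3)[C@H]2CO)cc1O | target

## Step count and least certain steps

Total: 32 steps. Longest linear sequence: 18 steps (steps 1, 15–18 and 20–32, from 1 through fragment 2 to 45); the fragment 1 branch is 12 steps before the union.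

**Step 29 (key step).** The most likely failure is that the cycloaddition is too slow. The C3 methoxy group raises the diene LUMO and both reacting alkyne carbons are hindered, so the ynol ether may be consumed by 1,3-silyl shift to the silylketene, by oligomerisation or by adventitious hydrolysis before it adds. Within the approach, silver bis(triflimide) AgNTf2 (monovalent silver) at room temperature or high pressure would be tried first. The fallback uses known chemistry and makes the biaryl bond by cross-coupling; it sets out from 10, 30 and 17 and comes back at 45. Lactone 10 is alkylated with bromide 30 (LiN(SiMe3)2) to the vanillyl-substituted lactone F1 and hydroxylated as in step 9 to the hydroxy lactone F2. BF3·OEt2 then ionises the benzylic lactone C–O bond and the vanillyl ring closes onto the cation, the acid-induced aryltetralin cyclisation known for this lignan class, to give the 1-aryltetralin hydroxy acid F3. BH3·SMe2 reduces F3 to the diol F4, and 2,2-dimethoxypropane with PPTS gives the acetonide aryl iodide F5. Iodide 17 is converted with bis(pinacolato)diboron, Pd(dppf)Cl2 and KOAc into the pinacol boronate F6. Suzuki–Miyaura coupling of F5 and F6 (Pd(OAc)2, SPhos, K3PO4, toluene/water) gives the protected biaryl F7, which differs from 42 only in a benzyl instead of a silyl group on the ring C phenol. TsOH in methanol removes the triethylsilyl ether and the acetonide to give the hexabenzyl ether F8, and hydrogenolysis as in step 32 gives 45.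

**Step 22.** The allyl cation is only monosubstituted, so ionisation of the lactone may be incomplete; slow cleavage of benzyl ethers by the Lewis acid could then take over, or trans control at C1 could be insufficient. The fallback sets out from 32 and comes back at 34. LiAlH4 reduces 32 to the triol F9, whose secondary allylic alcohol ionises under catalysis; Bi(OTf)3 (5 mol %) in MeNO2/CH2Cl2 then effects the dehydrative intramolecular Friedel–Crafts allylation, known for allylic alcohols tethered to dialkoxyarenes, and gives diol 34 directly. Any cyclic ether formed by capture of the cation by the primary hydroxyl is itself an allylic ether and re-enters the equilibrium.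

**Step 28.** The phosphonate anion may fail to add to the poorly electrophilic vinylogous formamide, or the acetal may be lost during the acidic ring closure. The fallback sets out from 38 and comes back at 40. The lithium enolate of methyl methoxyacetate (LiN(i-Pr)2, THF, −78 °C) adds 1,2 to the formyl group to give the aldol adduct F10. Quenching with acetic acid expels dimethylamine and gives the 4-formyl-2-methoxybut-3-enoate F11. DBU in toluene then closes the dienolate oxygen onto the ester to give 40 under basic conditions that the acetal tolerates.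

**Step 9 (and its twin, step 21).** Facial selectivity may erode, because the γ-aryl group lies on the face the oxidant must use, or the hindered enolate may condense with the sulfonimine by-product. The fallback sets out from 10 and 11 and comes back at 14. MnO2 oxidises 11 to 3-(benzyloxy)-4-methoxybenzaldehyde F12. The lithium enolate of 10 is condensed with F12 and the aldol is dehydrated (MsCl, Et3N, then DBU) to the (E)-benzylidene lactone F13. OsO4 (catalytic) with N-methylmorpholine N-oxide dihydroxylates the exocyclic alkene anti to CH2OBn to give the diol F14, whose tertiary hydroxyl already has the configuration of 14. Et3SiH/CF3CO2H then removes the secondary p-methoxybenzylic hydroxyl by ionic hydrogenation and gives 14; the tertiary center is α to the lactone carbonyl, which disfavours a pinacol shift.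

**Step 14.** Oxygen transfer to the hindered ortho-substituted acetylide may be incomplete, or the ynol ether may hydrolyse or rearrange to the ketene during isolation. The fallback sets out from 17 and comes back at 21. Palladium-catalysed methoxycarbonylation (Pd(OAc)2, dppp, CO, MeOH, Et3N) gives the ring A methyl ester F15. Kowalski homologation (CH2Br2 with lithium 2,2,6,6-tetramethylpiperidide, then n-BuLi) rearranges the derived dibromomethyl ketone enolate to the same ynolate 20, which i-Pr3SiOTf silylates to 21.

## Further compounds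

F1 | step 29 | (2S,3R,4S)-4-(4-benzyloxy-3-methoxybenzyl)-2-(4-benzyloxy-3-iodo-5-methoxyphenyl)-3-[(benzyloxy)methyl]tetrahydrofuran-5-one | COc1cc(C[C@@H]2C(=O)O[C@H](c3cc(OC)c(OCc4ccccc4)c(I)c3)[C@H]2COCc2ccccc2)ccc1OCc1ccccc1
F2 | step 29 | 4-hydroxy derivative of F1 (OH trans to CH2OBn) | COc1cc(C[C@@]2(O)C(=O)O[C@H](c3cc(OC)c(OCc4ccccc4)c(I)c3)[C@H]2COCc2ccccc2)ccc1OCc1ccccc1
F3 | step 29 | (1S,2S,3S)-1-(4-benzyloxy-3-iodo-5-methoxyphenyl)-7-(benzyloxy)-2-[(benzyloxy)methyl]-3-hydroxy-6-methoxy-1,2,3,4-tetrahydronaphthalene-3-carboxylic acid | COc1cc([C@H]2c3cc(OCc4ccccc4)c(OC)cc3C[C@@](O)(C(=O)O)[C@@H]2COCc2ccccc2)cc(I)c1OCc1ccccc1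
F4 | step 29 | diol from F3 (CH2OH in place of CO2H) | COc1cc([C@H]2c3cc(OCc4ccccc4)c(OC)cc3C[C@@](O)(CO)[C@@H]2COCc2ccccc2)cc(I)c1OCc1ccccc1
F5 | step 29 | isopropylidene acetal of F4 (aryl iodide on ring C) | COc1cc([C@H]2c3cc(OCc4ccccc4)c(OC)cc3C[C@]3(OC(C)(C)OC3)[C@@H]2COCc2ccccc2)cc(I)c1OCc1ccccc1
F6 | step 29 | pinacol boronate of 17 (boron in place of iodine on ring A) | COc1ccc(C[C@@]2(O[Si](CC)(CC)CC)CO[C@H](c3cc(OC)c(OCc4ccccc4)c(B4OC(C)(C)C(C)(C)O4)c3)[C@H]2COCc2ccccc2)cc1OCc1ccccc1
F7 | step 29 | protected biaryl with six benzyl ethers, tertiary triethylsilyl ether and isopropylidene acetal | COc1ccc(C[C@@]2(O[Si](CC)(CC)CC)CO[C@H](c3cc(OC)c(OCc4ccccc4)c(-c4cc([C@H]5c6cc(OCc7ccccc7)c(OC)cc6C[C@]6(OC(C)(C)OC6)[C@@H]5COCc5ccccc5)cc(OC)c4OCc4ccccc4)c3)[C@H]2COCc2ccccc2)cc1OCc1ccccc1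
F8 | step 29 | hexabenzyl ether of the target | COc1ccc(C[C@@]2(O)CO[C@H](c3cc(OC)c(OCc4ccccc4)c(-c4cc([C@H]5c6cc(OCc7ccccc7)c(OC)cc6C[C@@](O)(CO)[C@@H]5COCc5ccccc5)cc(OC)c4OCc4ccccc4)c3)[C@H]2COCc2ccccc2)cc1OCc1ccccc1
F9 | step 22 | acyclic triol from 32 (allylic alcohol, tertiary alcohol and primary alcohol) | COc1cc(C[C@@](O)(CO)[C@H](COCc2ccccc2)[C@H](O)C=C)ccc1OCc1ccccc1
F10 | step 28 | aldol adduct of 38 with methyl methoxyacetate (mixture at the two new centers) | COC(=O)C(OC)C(O)C(=CN(C)C)[C@H]1c2cc(OCc3ccccc3)c(OC)cc2C[C@]2(OC(C)(C)OC2)[C@@H]1COCc1ccccc1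
F11 | step 28 | methyl 4-formyl-2-methoxy-4-(protected tetralin-1-yl)but-3-enoate (mixture at C2 and of alkene isomers) | COC(=O)C(OC)C=C(C=O)[C@H]1c2cc(OCc3ccccc3)c(OC)cc2C[C@]2(OC(C)(C)OC2)[C@@H]1COCc1ccccc1
F12 | step 9 | 3-(benzyloxy)-4-methoxybenzaldehyde | COc1ccc(C=O)cc1OCc1ccccc1
F13 | step 9 | (E)-4-(3-benzyloxy-4-methoxybenzylidene) lactone from 10 | COc1ccc(/C=C2/C(=O)O[C@H](c3cc(OC)c(OCc4ccccc4)c(I)c3)[C@H]2COCc2ccccc2)cc1OCc1ccccc1
F14 | step 9 | diol from F13 (tertiary OH as in 14, secondary benzylic OH S) | COc1ccc([C@H](O)[C@@]2(O)C(=O)O[C@H](c3cc(OC)c(OCc4ccccc4)c(I)c3)[C@H]2COCc2ccccc2)cc1OCc1ccccc1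
F15 | step 14 | ring A methyl ester (CO2Me in place of iodine in 17) | COc1ccc(C[C@@]2(O[Si](CC)(CC)CC)CO[C@H](c3cc(OC)c(OCc4ccccc4)c(C(=O)OC)c3)[C@H]2COCc2ccccc2)cc1OCc1ccccc1
A1 | alternative 1 | bis(tetrahydrofuran) dimer, both halves olivil-type rings, ring B phenol as acetate | COc1ccc(C[C@@]2(O)CO[C@H](c3cc(OC)c(O)c(-c4cc([C@H]5OC[C@](O)(Cc6ccc(O)c(OC)c6)[C@@H]5CO)cc(OC)c4O)c3)[C@H]2CO)cc1OC(C)=O
A2 | alternative 1 | target monoacetate (acetate on the ring B phenol) | COc1ccc(C[C@@]2(O)CO[C@H](c3cc(OC)c(O)c(-c4cc([C@H]5c6cc(O)c(OC)cc6C[C@@](O)(CO)[C@@H]5CO)cc(OC)c4O)c3)[C@H]2CO)cc1OC(C)=O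
A3 | alternative 2 | acyclic 1,7-diyne with ring C at the propargylic C1 and a diisopropylsilyl-tethered methoxyalkyne on the C2 CH2O arm | COc1cc(C2OCCO2)cc(-c3cc([C@@H](C#C)[C@@H](CO[Si](C(C)C)(C(C)C)C#COC)[C@]4(CC#C)OC(C)(C)OC4)cc(OC)c3OCc3ccccc3)c1OCc1ccccc1
A4 | alternative 2 | tetralin with ring D closed and its future phenol carbon silylated within a siloxane ring | COc1cc(C2OCCO2)cc(-c3cc([C@H]4c5cc6c(OC)cc5C[C@]5(OC(C)(C)OC5)[C@@H]4CO[Si]6(C(C)C)C(C)C)cc(OC)c3OCc3ccccc3)c1OCc1ccccc1
A5 | alternative 3 | tetrahydrofuran-4-one whose C3 CH2O arm carries ring B as a benzylic ether | COc1ccc(COC[C@H]2C(=O)CO[C@@H]2c2cc(OC)c(OC(=O)C(C)(C)C)c(-c3cc([C@H]4c5cc(OCc6ccccc6)c(OC)cc5C[C@]5(OC(C)(C)OC5)[C@@H]4COCc4ccccc4)cc(OC)c3OCc3ccccc3)c2)cc1OCc1ccccc1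
A6 | alternative 3 | cis-fused bridgehead-hydroxy furofuran | COc1ccc([C@H]2OC[C@H]3[C@]2(O)CO[C@@H]3c3cc(OC)c(OC(=O)C(C)(C)C)c(-c4cc([C@H]5c6cc(OCc7ccccc7)c(OC)cc6C[C@]6(OC(C)(C)OC6)[C@@H]5COCc5ccccc5)cc(OC)c4OCc4ccccc4)c3)cc1OCc1ccccc1
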